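## Retrosynthetic overview

1. Target 28 comes from diol 27 by acetylation of the C5 and C7 hydroxyls (last step).
2. Ring B (tetrahydrofuran, formed last) comes from 5-exo opening of a cis-5,6-epoxide by the C12 tertiary hydroxyl: C6–O bond formed with inversion, C5–OH released.
3. The key C7–C8 bond comes from an intermolecular lithium aldol between chloro enone 15 (ring A, present from the start, carries C12) and cis-epoxy aldehyde 23 (C1–C7).
4. Enone 15 comes from (S)-4-silyloxycyclopentenone 1: propargylation anti to OTBS, acetylide alkylation, Lindlar reduction, oxidation, then α-chlorination through the epoxy ketone.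
5. Aldehyde 23 comes from hex-5-ynoic acid 16: hydroxymethylation, Lindlar reduction, Sharpless epoxidation with L-(+)-diethyl tartrate, oxidation.

Assumption: atom labels C1–C20 are prostanoid-style chain numbers (C1 ester carbon, C5 side-chain CH–OAc, C6 ring CH–O, C7 ring CH–OAc, C8 ring-fusion CH, C9 ketone, C10 C–Cl, C11 =CH, C12 quaternary C–O, C13–C20 octenyl); ring A is the chlorocyclopentenone, ring B the tetrahydrofuran; enone 1 and acid 16 are taken as commercial.

## Route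

Step 1
Reactants: 1 (S)-4-[(tert-butyldimethylsilyl)oxy]cyclopent-2-en-1-one; 2 propargyl bromide (3-bromoprop-1-yne)
Product: 4 (1R,4S)-4-[(tert-butyldimethylsilyl)oxy]-1-(prop-2-yn-1-yl)cyclopent-2-en-1-ol, via allenylmagnesium bromide 3 (not isolated)
Conditions: 2, Mg, HgCl2 (cat.), Et2O, 0 °C; then 1, −78 °C; sat. aq NH4Cl
Reagents that add atoms: none
Why: Barbier-type propargylation with an allenyl Grignard reagent (SE2′) adds 1,2 to the enone carbonyl from the face anti to the C4 silyloxy group, which sets the tertiary carbinol (future C12) with OH cis to OTBS and leaves a terminal alkyne for chain extension.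

Step 2
Reactants: 4 (1R,4S)-4-[(tert-butyldimethylsilyl)oxy]-1-(prop-2-yn-1-yl)cyclopent-2-en-1-ol; 5 1-iodopentane
Product: 7 (1R,4S)-4-[(tert-butyldimethylsilyl)oxy]-1-(oct-2-yn-1-yl)cyclopent-2-en-1-ol, via dilithium alkoxide acetylide 6 (not isolated)
Conditions: n-BuLi (2.2 equiv), THF, −78 → −20 °C; DMPU, 5, −20 °C → rt; sat. aq NH4Cl
Reagents that add atoms: none
Why: Acetylide alkylation (SN2) of the alkoxide–acetylide dianion takes place at the far more nucleophilic sp carbon and completes the C13–C20 chain without touching a stereocentre.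

Step 3
Reactants: 7 (1R,4S)-4-[(tert-butyldimethylsilyl)oxy]-1-(oct-2-yn-1-yl)cyclopent-2-en-1-ol
Product: 8 (1R,4S)-4-[(tert-butyldimethylsilyl)oxy]-1-[(2Z)-oct-2-en-1-yl]cyclopent-2-en-1-ol
Conditions: H2 (1 atm), Pd/CaCO3 poisoned with Pb(OAc)2, quinoline, hexane/EtOAc, rt
Reagents that add atoms: none
Why: Lindlar semihydrogenation adds H2 syn to the alkyne on the poisoned palladium surface and gives the Z-alkene, while the ring alkene and the silyl ether are untouched.

Step 4
Reactants: 8 (1R,4S)-4-[(tert-butyldimethylsilyl)oxy]-1-[(2Z)-oct-2-en-1-yl]cyclopent-2-en-1-ol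
Product: 9 (1R,4S)-1-[(2Z)-oct-2-en-1-yl]cyclopent-2-ene-1,4-diol
Conditions: TBAF (1.2 equiv), THF, 0 °C → rt
Reagents that add atoms: none
Why: Fluoride-mediated desilylation frees the secondary allylic alcohol under non-acidic conditions that spare the ionisable tertiary allylic alcohol.

Step 5
Reactants: 9 (1R,4S)-1-[(2Z)-oct-2-en-1-yl]cyclopent-2-ene-1,4-diol
Product: 10 (4R)-4-hydroxy-4-[(2Z)-oct-2-en-1-yl]cyclopent-2-en-1-one
Conditions: MnO2 (15 equiv), CH2Cl2, rt
Reagents that add atoms: none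
Why: Chemoselective allylic oxidation with MnO2 converts only the secondary allylic alcohol into the enone, because the tertiary carbinol has no carbinol hydrogen and its configuration is not touched.

Step 6
Reactants: 10 (4R)-4-hydroxy-4-[(2Z)-oct-2-en-1-yl]cyclopent-2-en-1-one
Product: 11 (1R,4R,5S)-4-hydroxy-4-[(2Z)-oct-2-en-1-yl]-6-oxabicyclo[3.1.0]hexan-2-one
Conditions: 30% aq H2O2, NaOH (0.2 equiv), MeOH, −10 → 0 °C
Reagents that add atoms: hydrogen peroxide OO
Why: Weitz–Scheffer nucleophilic epoxidation attacks only the electron-poor enone C=C (the isolated Z-alkene is inert), mainly on the face of the hydroxyl away from the octenyl chain, and the epoxide configuration is erased again in step 8.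

Step 7
Reactants: 11 (1R,4R,5S)-4-hydroxy-4-[(2Z)-oct-2-en-1-yl]-6-oxabicyclo[3.1.0]hexan-2-one
Product: 12 (2S,3R,4R)-2-chloro-3,4-dihydroxy-4-[(2Z)-oct-2-en-1-yl]cyclopentan-1-one
Conditions: HCl (2 M in Et2O, 1.5 equiv), CH2Cl2, −20 → 0 °C
Reagents that add atoms: hydrogen chloride Cl
Why: Acid-mediated epoxide opening (SN2, anti) puts chloride on the carbonyl-activated α-carbon and not on the β-carbon, which is neopentyl-like next to the quaternary carbinol, giving the trans α-chloro-β-hydroxy ketone.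

Step 8
Reactants: 12 (2S,3R,4R)-2-chloro-3,4-dihydroxy-4-[(2Z)-oct-2-en-1-yl]cyclopentan-1-one
Product: 14 (4R)-2-chloro-4-hydroxy-4-[(2Z)-oct-2-en-1-yl]cyclopent-2-en-1-one, via mesylate 13 (not isolated)
Conditions: MsCl (1.3 equiv), Et3N (3 equiv), CH2Cl2, −10 °C → rt
Reagents that add atoms: none
Why: Mesylation of the only secondary alcohol followed by E1cB elimination through the acidic α-chloro ketone proton regenerates the enone with chlorine on the α-carbon, and the tertiary alcohol stays because hydroxide is a poor leaving group.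

Step 9
Reactants: 14 (4R)-2-chloro-4-hydroxy-4-[(2Z)-oct-2-en-1-yl]cyclopent-2-en-1-one
Product: 15 (4R)-2-chloro-4-[(2Z)-oct-2-en-1-yl]-4-[(trimethylsilyl)oxy]cyclopent-2-en-1-one
Conditions: TMSCl (1.5 equiv), imidazole (3 equiv), DMF, 0 °C → rt
Reagents that add atoms: chlorotrimethylsilane C[Si](C)(C)Cl
Why: Silyl ether formation caps the tertiary alcohol with a small group so that one defined lithium enolate can be made in step 15 and the group falls off again with trace acid.

Step 10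
Reactants: 16 hex-5-ynoic acid; 17 paraformaldehyde
Product: 19 7-hydroxyhept-5-ynoic acid, via dilithium carboxylate acetylide 18 (not isolated)
Conditions: n-BuLi (2.1 equiv), THF/DMPU, −78 → 0 °C; (CH2O)n, 0 °C → rt; 1 M HCl
Reagents that add atoms: none
Why: Alkynylation of formaldehyde by the carboxylate–acetylide dianion occurs at the acetylide carbon and gives the propargylic alcohol with the complete C1–C7 chain.

Step 11
Reactants: 19 7-hydroxyhept-5-ynoic acid
Product: 20 methyl 7-hydroxyhept-5-ynoate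
Conditions: MeOH, H2SO4 (cat.), rt, 16 h
Reagents that add atoms: methanol CO
Why: Fischer esterification in excess methanol converts the acid into the methyl ester while the primary propargylic alcohol is inert.

Step 12
Reactants: 20 methyl 7-hydroxyhept-5-ynoate
Product: 21 methyl (5Z)-7-hydroxyhept-5-enoate
Conditions: H2 (1 atm), Pd/CaCO3 poisoned with Pb(OAc)2, quinoline, EtOAc, rt
Reagents that add atoms: none
Why: Lindlar semihydrogenation gives the Z-allylic alcohol by syn addition of H2, the geometry needed for a cis-epoxide.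

Step 13
Reactants: 21 methyl (5Z)-7-hydroxyhept-5-enoate
Product: 22 methyl 4-[(2R,3S)-3-(hydroxymethyl)oxiran-2-yl]butanoate
Conditions: Ti(OiPr)4 (0.2 equiv), L-(+)-diethyl tartrate (0.24 equiv), t-BuOOH (2 equiv, decane), 4 Å MS, CH2Cl2, −20 °C, 48 h
Reagents that add atoms: tert-butyl hydroperoxide CC(C)(C)OO
Why: Katsuki–Sharpless asymmetric epoxidation delivers oxygen to one face of the Z-allylic alcohol under control of the titanium–L-(+)-tartrate complex, giving the cis (2R,3S)-epoxy alcohol that fixes C5 and the later inverted C6 (about 85–90% ee expected, the minor enantiomer being removed as diastereomers after step 15).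

Step 14
Reactants: 22 methyl 4-[(2R,3S)-3-(hydroxymethyl)oxiran-2-yl]butanoate
Product: 23 methyl 4-[(2R,3R)-3-formyloxiran-2-yl]butanoate
Conditions: PhI(OAc)2 (1.1 equiv), TEMPO (0.1 equiv), CH2Cl2, rt; used crude at once
Reagents that add atoms: none
Why: The oxoammonium-mediated TEMPO oxidation stops at the aldehyde under near-neutral conditions, so the base-labile cis-epoxy aldehyde is not epimerised.

Step 15
Reactants: 15 (4R)-2-chloro-4-[(2Z)-oct-2-en-1-yl]-4-[(trimethylsilyl)oxy]cyclopent-2-en-1-one; 23 methyl 4-[(2R,3R)-3-formyloxiran-2-yl]butanoate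
Product: 25 methyl 4-[(2R,3S)-3-[(S)-[(1S,5R)-3-chloro-5-[(2Z)-oct-2-en-1-yl]-2-oxo-5-[(trimethylsilyl)oxy]cyclopent-3-en-1-yl](hydroxy)methyl]oxiran-2-yl]butanoate, via lithium dienolate 24 (not isolated)
Conditions: LDA (1.05 equiv), THF, −78 °C, 30 min; 23 (1.3 equiv), −78 °C, 20 min; sat. aq NH4Cl at −78 °C
Reagents that add atoms: none
Why: In this intermolecular lithium aldol (Zimmerman–Traxler) the cyclic E-enolate, which cannot expel the β-silyloxy group because that would give a cyclopentadienone, attacks the aldehyde on the face anti to the octenyl chain (C8, cis to the small OSiMe3) through a chair that gives the anti C7/C8 adduct, and this is also the Felkin–Anh face of the α-epoxy aldehyde (C7–OH anti to the epoxide oxygen), so C7 and C8 are set in a matched case.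

Step 16
Reactants: 25 methyl 4-[(2R,3S)-3-[(S)-[(1S,5R)-3-chloro-5-[(2Z)-oct-2-en-1-yl]-2-oxo-5-[(trimethylsilyl)oxy]cyclopent-3-en-1-yl](hydroxy)methyl]oxiran-2-yl]butanoate
Product: 27 methyl (5R)-5-[(2S,3S,3aS,6aR)-5-chloro-3-hydroxy-6a-[(2Z)-oct-2-en-1-yl]-4-oxo-3,3a,4,6a-tetrahydro-2H-cyclopenta[b]furan-2-yl]-5-hydroxypentanoate, via desilylated epoxy diol 26 (not isolated)
Conditions: CSA (0.1 equiv), MeOH (5 equiv), CH2Cl2, 0 °C → rt; crude product taken on at once
Reagents that add atoms: none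
Why: Acid removes the trimethylsilyl group and the freed C12 hydroxyl opens the protonated cis-epoxide by 5-exo-tet SN2 attack at C6 with inversion (C5–O retained), which closes ring B with the only possible cis ring fusion and gives C6 and C5 in the target configuration.

Step 17
Reactants: 27 methyl (5R)-5-[(2S,3S,3aS,6aR)-5-chloro-3-hydroxy-6a-[(2Z)-oct-2-en-1-yl]-4-oxo-3,3a,4,6a-tetrahydro-2H-cyclopenta[b]furan-2-yl]-5-hydroxypentanoate
Product: 28 methyl (5R)-5-(acetyloxy)-5-[(2S,3S,3aS,6aR)-3-(acetyloxy)-5-chloro-6a-[(2Z)-oct-2-en-1-yl]-4-oxo-3,3a,4,6a-tetrahydro-2H-cyclopenta[b]furan-2-yl]pentanoate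
Conditions: Ac2O (4 equiv), pyridine, DMAP (0.05 equiv), CH2Cl2, 0 °C
Reagents that add atoms: acetic anhydride CC(=O)OC(C)=O
Why: Nucleophile-catalysed acylation of both secondary alcohols at 0 °C is fast enough to outrun β-elimination of the C7 acetate and lactonisation of the C5 hydroxy ester, and no stereocentre is touched.

## Compound list

1 | (S)-4-[(tert-butyldimethylsilyl)oxy]cyclopent-2-en-1-one | O=C1C=C[C@@H](O[Si](C)(C)C(C)(C)C)C1 | starting material
2 | propargyl bromide (3-bromoprop-1-yne) | C#CCBr | starting material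
3 | allenylmagnesium bromide | C=C=C[Mg]Br | intermediate
4 | (1R,4S)-4-[(tert-butyldimethylsilyl)oxy]-1-(prop-2-yn-1-yl)cyclopent-2-en-1-ol | C#CC[C@]1(O)C=C[C@@H](O[Si](C)(C)C(C)(C)C)C1 | intermediate
5 | 1-iodopentane | CCCCCI | starting material
6 | dilithium alkoxide acetylide of 4 | [Li]C#CC[C@]1(O[Li])C=C[C@@H](O[Si](C)(C)C(C)(C)C)C1 | intermediate
7 | (1R,4S)-4-[(tert-butyldimethylsilyl)oxy]-1-(oct-2-yn-1-yl)cyclopent-2-en-1-ol | CCCCCC#CC[C@]1(O)C=C[C@@H](O[Si](C)(C)C(C)(C)C)C1 | intermediate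
8 | (1R,4S)-4-[(tert-butyldimethylsilyl)oxy]-1-[(2Z)-oct-2-en-1-yl]cyclopent-2-en-1-ol | CCCCC/C=C\C[C@]1(O)C=C[C@@H](O[Si](C)(C)C(C)(C)C)C1 | intermediate
9 | (1R,4S)-1-[(2Z)-oct-2-en-1-yl]cyclopent-2-ene-1,4-diol | CCCCC/C=C\C[C@]1(O)C=C[C@@H](O)C1 | intermediate
10 | (4R)-4-hydroxy-4-[(2Z)-oct-2-en-1-yl]cyclopent-2-en-1-one | CCCCC/C=C\C[C@]1(O)C=CC(=O)C1 | intermediate
11 | (1R,4R,5S)-4-hydroxy-4-[(2Z)-oct-2-en-1-yl]-6-oxabicyclo[3.1.0]hexan-2-one (epoxide cis to OH, expected major isomer) | CCCCC/C=C\C[C@]1(O)[C@H]2O[C@H]2C(=O)C1 | intermediate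
12 | (2S,3R,4R)-2-chloro-3,4-dihydroxy-4-[(2Z)-oct-2-en-1-yl]cyclopentan-1-one | CCCCC/C=C\C[C@]1(O)[C@@H](O)[C@H](Cl)C(=O)C1 | intermediate
13 | (1R,2R,5S)-5-chloro-2-hydroxy-2-[(2Z)-oct-2-en-1-yl]-4-oxocyclopentyl methanesulfonate | CCCCC/C=C\C[C@]1(O)[C@@H](OS(C)(=O)=O)[C@H](Cl)C(=O)C1 | intermediate
14 | (4R)-2-chloro-4-hydroxy-4-[(2Z)-oct-2-en-1-yl]cyclopent-2-en-1-one | CCCCC/C=C\C[C@]1(O)C=C(Cl)C(=O)C1 | intermediate
15 | (4R)-2-chloro-4-[(2Z)-oct-2-en-1-yl]-4-[(trimethylsilyl)oxy]cyclopent-2-en-1-one | CCCCC/C=C\C[C@]1(O[Si](C)(C)C)C=C(Cl)C(=O)C1 | intermediate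
16 | hex-5-ynoic acid | C#CCCCC(=O)O | starting material
17 | paraformaldehyde (formaldehyde source) | C=O | starting material
18 | dilithium carboxylate acetylide of 16 | [Li]C#CCCCC(=O)O[Li] | intermediate
19 | 7-hydroxyhept-5-ynoic acid | OCC#CCCCC(=O)O | intermediate
20 | methyl 7-hydroxyhept-5-ynoate | COC(=O)CCCC#CCO | intermediate
21 | methyl (5Z)-7-hydroxyhept-5-enoate | COC(=O)CCC/C=C\CO | intermediate
22 | methyl 4-[(2R,3S)-3-(hydroxymethyl)oxiran-2-yl]butanoate (cis-epoxide) | OC[C@@H]1O[C@@H]1CCCC(=O)OC | intermediate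
23 | methyl 4-[(2R,3R)-3-formyloxiran-2-yl]butanoate (cis-epoxide) | O=C[C@@H]1O[C@@H]1CCCC(=O)OC | intermediate
24 | lithium dienolate of 15 | CCCCC/C=C\C[C@]1(O[Si](C)(C)C)C=C(Cl)C(O[Li])=C1 | intermediate
25 | methyl 4-[(2R,3S)-3-[(S)-[(1S,5R)-3-chloro-5-[(2Z)-oct-2-en-1-yl]-2-oxo-5-[(trimethylsilyl)oxy]cyclopent-3-en-1-yl](hydroxy)methyl]oxiran-2-yl]butanoate | CCCCC/C=C\C[C@]1(O[Si](C)(C)C)C=C(Cl)C(=O)[C@H]1[C@H](O)[C@@H]2O[C@@H]2CCCC(=O)OC | intermediate
26 | methyl 4-[(2R,3S)-3-[(S)-[(1S,5R)-3-chloro-5-hydroxy-5-[(2Z)-oct-2-en-1-yl]-2-oxocyclopent-3-en-1-yl](hydroxy)methyl]oxiran-2-yl]butanoate | CCCCC/C=C\C[C@]1(O)C=C(Cl)C(=O)[C@H]1[C@H](O)[C@@H]2O[C@@H]2CCCC(=O)OC | intermediate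
27 | methyl (5R)-5-[(2S,3S,3aS,6aR)-5-chloro-3-hydroxy-6a-[(2Z)-oct-2-en-1-yl]-4-oxo-3,3a,4,6a-tetrahydro-2H-cyclopenta[b]furan-2-yl]-5-hydroxypentanoate | CCCCC/C=C\C[C@]12C=C(Cl)C(=O)[C@H]1[C@H](O)[C@H]([C@@H](CCCC(=O)OC)O)O2 | intermediate
28 | methyl (5R)-5-(acetyloxy)-5-[(2S,3S,3aS,6aR)-3-(acetyloxy)-5-chloro-6a-[(2Z)-oct-2-en-1-yl]-4-oxo-3,3a,4,6a-tetrahydro-2H-cyclopenta[b]furan-2-yl]pentanoate | CCCCC/C=C\C[C@]12C=C(Cl)C(=O)[C@H]1[C@H](OC(C)=O)[C@H]([C@@H](CCCC(=O)OC)OC(C)=O)O2 | target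

## Step count and risks

Total steps: 17. Longest linear sequence: 12 steps (steps 1–9, then 15–17); the aldehyde branch is steps 10–14.

The three steps most likely to fail:

**Step 15 (aldol).** The face of the enolate that the aldehyde takes (cis to OSiMe3) rests on a steric and stereoelectronic argument, not on a close precedent; the C8 epimer cannot close ring B. The fallback replaces steric control by internal delivery. It sets out from 14: adding 14 to LDA (2.2 equiv, THF, −78 °C) gives the dilithium alkoxide dienolate of 14 F4, whose C12 lithium alkoxide binds aldehyde 23 and delivers it to its own face. NH4Cl quench gives the epoxy diol directly, so the fallback comes back to the route at 26, which CSA alone then closes to 27.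

**Step 16 (desilylation and ring closure).** Acid could instead give 6-endo attack at C5, dehydrate the β-hydroxy ketone, or lactonise the freed C5 hydroxy ester. The fallback closes ring B on an alkene and not on an epoxide. It sets out from 21 (with enolate 24 made from 15 as in step 15): MnO2 oxidation and equilibration with a trace of I2 gives methyl (5E)-7-oxohept-5-enoate F5. Aldol of 24 with F5 (same enolate face, same anti chair, no Felkin question) gives methyl (5E,7R)-7-[(1S,5R)-3-chloro-5-[(2Z)-oct-2-en-1-yl]-2-oxo-5-[(trimethylsilyl)oxy]cyclopent-3-en-1-yl]-7-hydroxyhept-5-enoate F6. PPTS in MeOH gives methyl (5E,7R)-7-[(1S,5R)-3-chloro-5-hydroxy-5-[(2Z)-oct-2-en-1-yl]-2-oxocyclopent-3-en-1-yl]-7-hydroxyhept-5-enoate F7. I2/NaHCO3 in MeCN at 0 °C then closes ring B by 5-exo iodoetherification, anti across the E-alkene and cis to the allylic hydroxyl (5-exo is much faster than 5-endo attack on the C14 alkene), giving methyl (5S)-5-[(2R,3S,3aS,6aR)-5-chloro-3-hydroxy-6a-[(2Z)-oct-2-en-1-yl]-4-oxo-3,3a,4,6a-tetrahydro-2H-cyclopenta[b]furan-2-yl]-5-iodopentanoate F8. CsOAc/18-crown-6 in DMF displaces iodide with inversion at C5 to methyl (5R)-5-(acetyloxy)-5-[(2R,3S,3aS,6aR)-5-chloro-3-hydroxy-6a-[(2Z)-oct-2-en-1-yl]-4-oxo-3,3a,4,6a-tetrahydro-2H-cyclopenta[b]furan-2-yl]pentanoate F9, and Ac2O/pyridine acetylates C7–OH, so the fallback comes back at 28.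

**Step 7 (opening of epoxy ketone 11).** Acid may dehydrate the tertiary aldol or open the epoxide unselectively. The fallback brings in chlorine by addition–elimination before the side-chain alkene exists. It sets out from 7: TBAF gives (1R,4S)-1-(oct-2-yn-1-yl)cyclopent-2-ene-1,4-diol F1 and MnO2 gives (4R)-4-hydroxy-4-(oct-2-yn-1-yl)cyclopent-2-en-1-one F2. PhICl2/pyridine in CH2Cl2 chlorinates the enone α-carbon (a dialkylalkyne is far less reactive to electrophilic chlorine than the Z-alkene of 10) to give (4R)-2-chloro-4-hydroxy-4-(oct-2-yn-1-yl)cyclopent-2-en-1-one F3. Lindlar semihydrogenation of F3 then comes back to the route at 14.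

## Further compounds

F1 | step 7 | (1R,4S)-1-(oct-2-yn-1-yl)cyclopent-2-ene-1,4-diol | CCCCCC#CC[C@]1(O)C=C[C@@H](O)C1
F2 | step 7 | (4R)-4-hydroxy-4-(oct-2-yn-1-yl)cyclopent-2-en-1-one | CCCCCC#CC[C@]1(O)C=CC(=O)C1
F3 | step 7 | (4R)-2-chloro-4-hydroxy-4-(oct-2-yn-1-yl)cyclopent-2-en-1-one | CCCCCC#CC[C@]1(O)C=C(Cl)C(=O)C1
F4 | step 15 | dilithium alkoxide dienolate of 14 | CCCCC/C=C\C[C@]1(O[Li])C=C(Cl)C(O[Li])=C1
F5 | step 16 | methyl (5E)-7-oxohept-5-enoate | COC(=O)CCC/C=C/C=O
F6 | step 16 | methyl (5E,7R)-7-[(1S,5R)-3-chloro-5-[(2Z)-oct-2-en-1-yl]-2-oxo-5-[(trimethylsilyl)oxy]cyclopent-3-en-1-yl]-7-hydroxyhept-5-enoate | CCCCC/C=C\C[C@]1(O[Si](C)(C)C)C=C(Cl)C(=O)[C@H]1[C@H](O)/C=C/CCCC(=O)OC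
F7 | step 16 | methyl (5E,7R)-7-[(1S,5R)-3-chloro-5-hydroxy-5-[(2Z)-oct-2-en-1-yl]-2-oxocyclopent-3-en-1-yl]-7-hydroxyhept-5-enoate | CCCCC/C=C\C[C@]1(O)C=C(Cl)C(=O)[C@H]1[C@H](O)/C=C/CCCC(=O)OC
F8 | step 16 | methyl (5S)-5-[(2R,3S,3aS,6aR)-5-chloro-3-hydroxy-6a-[(2Z)-oct-2-en-1-yl]-4-oxo-3,3a,4,6a-tetrahydro-2H-cyclopenta[b]furan-2-yl]-5-iodopentanoate | CCCCC/C=C\C[C@]12C=C(Cl)C(=O)[C@H]1[C@H](O)[C@H]([C@H](CCCC(=O)OC)I)O2
F9 | step 16 | methyl (5R)-5-(acetyloxy)-5-[(2R,3S,3aS,6aR)-5-chloro-3-hydroxy-6a-[(2Z)-oct-2-en-1-yl]-4-oxo-3,3a,4,6a-tetrahydro-2H-cyclopenta[b]furan-2-yl]pentanoate | CCCCC/C=C\C[C@]12C=C(Cl)C(=O)[C@H]1[C@H](O)[C@H]([C@@H](CCCC(=O)OC)OC(C)=O)O2
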